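**Assumption:** the SMILES is read as (2R,4'R,8'S)-δ-tocomonoenol, i.e. the natural tocopherol geometry at all three centres (8' is S only because the 11'-ene raises the priority of that branch). Geranyl acetate, 4-methoxy-2-methylphenol and (R)-citronellyl bromide are taken as catalogue items.

## Retrosynthetic overview

1. Target ⇐ its 6-O-methyl ether ⇐ Cu-catalysed C5'–C6' sp3–sp3 coupling of a (2R)-chroman C5-bromide with (R)-citronellylmagnesium bromide (C8' from the chiral pool; the terminal alkene never meets acid).
2. The pyran ring is the only ring made. It is closed the way tocopherol cyclase does it: enantioselective protonation of the 2'-ene of an ortho-(E)-allylphenol and 6-endo capture by the phenol oxygen, here with a confined chiral Brønsted acid at the C10 stage (sets C2).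
3. The allylphenol ⇐ prenyltransferase-like dehydrative ortho C-allylation of 4-methoxy-2-methylphenol with (2E,7S)-3,7-dimethyloct-2-ene-1,8-diol, then OH → Br.
4. The diol ⇐ geranyl acetate by terminal allylic oxidation and hydroxyl-directed asymmetric hydrogenation (sets C4').

## Route

**Step 1**
Reactants: 1 geranyl acetate [(2E)-3,7-dimethylocta-2,6-dien-1-yl acetate]
Product: 2 (2E,6E)-8-hydroxy-3,7-dimethylocta-2,6-dien-1-yl acetate
Conditions: SeO2 (0.1 equiv), t-BuOOH (70% aq., 3 equiv), salicylic acid (0.1 equiv), CH2Cl2, rt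
Reagents that add atoms: tert-butyl hydroperoxide, CC(C)(C)OO (terminal source of the new O, relayed by catalytic selenium dioxide, O=[Se]=O)
Why: Catalytic SeO2/t-BuOOH allylic oxidation (ene reaction, then [2,3]-sigmatropic shift) attacks the E-methyl of the electron-rich terminal trisubstituted alkene and leaves the acetate-deactivated 2-ene alone, giving the (E)-allylic alcohol.

**Step 2**
Reactants: 2 (2E,6E)-8-hydroxy-3,7-dimethylocta-2,6-dien-1-yl acetate
Product: 4 (2E,7S)-3,7-dimethyloct-2-ene-1,8-diol, via saturated hydroxy acetate 3 (not isolated)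
Conditions: Ru(OAc)2[(S)-BINAP] (1 mol%), H2 (100 atm), MeOH, 25 °C; vent, then K2CO3 (0.2 equiv), same MeOH solution, rt
Reagents that add atoms: none
Why: Noyori hydroxyl-directed asymmetric hydrogenation reduces only the alkene that chelates Ru through its allylic OH (the allylic-acetate alkene does not bind), and by analogy with geraniol → (R)-citronellol the (S)-BINAP catalyst should deliver H2 to the face that gives 7S ((R)-BINAP is used if the sense proves opposite), after which base-catalysed transesterification in the same methanol frees the allylic alcohol.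

**Step 3**
Reactants: 4 (2E,7S)-3,7-dimethyloct-2-ene-1,8-diol; 5 4-methoxy-2-methylphenol (2 equiv)
Product: 6 2-[(2E,7S)-8-hydroxy-3,7-dimethyloct-2-en-1-yl]-4-methoxy-6-methylphenol
Conditions: acidic Al2O3 (Brockmann I), ClCH2CH2Cl, 80 °C
Reagents that add atoms: none
Why: Alumina-templated dehydrative Friedel–Crafts ortho-allylation: the surface-bound phenol is alkylated, with loss of water, by the allyl cation from the only allylic alcohol (the saturated primary OH cannot ionise) at the single free position ortho to OH, with the E-alkene retained.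

**Step 4**
Reactants: 6 2-[(2E,7S)-8-hydroxy-3,7-dimethyloct-2-en-1-yl]-4-methoxy-6-methylphenol
Product: 7 2-[(2E,7S)-8-bromo-3,7-dimethyloct-2-en-1-yl]-4-methoxy-6-methylphenol
Conditions: CBr4 (1.3 equiv), PPh3 (1.4 equiv), 2,6-lutidine (0.3 equiv), CH2Cl2, 0 °C
Reagents that add atoms: carbon tetrabromide, BrC(Br)(Br)Br
Why: Appel bromination converts only the primary aliphatic alcohol, under buffered near-neutral conditions that leave the phenol, the acid-sensitive ortho-allyl alkene and the 7S centre (not a reacting carbon) untouched.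

**Step 5**
Reactants: 7 2-[(2E,7S)-8-bromo-3,7-dimethyloct-2-en-1-yl]-4-methoxy-6-methylphenol
Product: 8 (2R)-2-[(4S)-5-bromo-4-methylpentyl]-6-methoxy-2,8-dimethylchromane
Conditions: confined chiral imidodiphosphorimidate (IDPi) Brønsted acid (BINOL-derived, N-triflyl core, bulky 3,3'-aryl groups; 5 mol%), cyclohexane/CHCl3 4:1, 40 °C
Reagents that add atoms: none
Why: Proposed new method: the strongly acidic, confined IDPi anion hydrogen-bonds the phenol OH while its proton is delivered to C2' of the E-trisubstituted alkene, so that C–O bond formation at the developing tertiary centre C3' is concerted but asynchronous (anti addition, 6-endo) inside the chiral pocket and one alkene face is selected, giving 2R under catalyst control independent of the remote 7'S centre (the mirror-image catalyst is used if the first run shows the 2S sense); this is the tocopherol-cyclase reaction in vitro, and the closest known reaction types are the IDPi-catalysed asymmetric intramolecular hydroalkoxylation of unactivated alkenols and chiral-acid-induced protonative cyclisations of ortho-prenylphenols.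

**Step 6**
Reactants: 8 (2R)-2-[(4S)-5-bromo-4-methylpentyl]-6-methoxy-2,8-dimethylchromane; 9 (R)-citronellyl bromide [(6R)-8-bromo-2,6-dimethyloct-2-ene] (1.5 equiv)
Product: 11 (2R)-6-methoxy-2,8-dimethyl-2-[(4R,8S)-4,8,12-trimethyltridec-11-en-1-yl]chromane, via (R)-citronellylmagnesium bromide 10 (not isolated)
Conditions: 9, Mg, THF, rt; then 8, Li2CuCl4 (5 mol%), NMP (4 equiv), THF, 0 °C → rt
Reagents that add atoms: none
Why: Cu-catalysed sp3–sp3 Grignard cross-coupling (Kochi/Cahiez type) of a primary alkyl bromide, in which neither stereocentre is at a reacting carbon, so 4'R (the 7S centre of step 2, renamed by the priority change) and 8'S (chiral pool) are carried through unchanged.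

**Step 7**
Reactants: 11 (2R)-6-methoxy-2,8-dimethyl-2-[(4R,8S)-4,8,12-trimethyltridec-11-en-1-yl]chromane
Product: 12 (2R)-2,8-dimethyl-2-[(4R,8S)-4,8,12-trimethyltridec-11-en-1-yl]chroman-6-ol (CNP0221369.1)
Conditions: NaSEt (5 equiv), DMF, 130 °C; aq. HCl work-up
Reagents that add atoms: none
Why: SN2 O-demethylation of the unhindered aryl methyl ether by thiolate (attack at methyl, not at the tertiary chroman C–O), under basic conditions that do not touch the isopropylidene alkene or any stereocentre.

## Compound list

1 | geranyl acetate, (2E)-3,7-dimethylocta-2,6-dien-1-yl acetate | CC(C)=CCC/C(C)=C/COC(C)=O | starting material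
2 | (2E,6E)-8-hydroxy-3,7-dimethylocta-2,6-dien-1-yl acetate | CC(=O)OC/C=C(\C)CC/C=C(\C)CO | intermediate
3 | (2E,7S)-8-hydroxy-3,7-dimethyloct-2-en-1-yl acetate | CC(=O)OC/C=C(\C)CCC[C@H](C)CO | intermediate (not isolated)
4 | (2E,7S)-3,7-dimethyloct-2-ene-1,8-diol | OC/C=C(\C)CCC[C@H](C)CO | intermediate
5 | 4-methoxy-2-methylphenol | COc1ccc(O)c(C)c1 | starting material
6 | 2-[(2E,7S)-8-hydroxy-3,7-dimethyloct-2-en-1-yl]-4-methoxy-6-methylphenol | COc1cc(C)c(O)c(C/C=C(\C)CCC[C@H](C)CO)c1 | intermediate
7 | 2-[(2E,7S)-8-bromo-3,7-dimethyloct-2-en-1-yl]-4-methoxy-6-methylphenol | COc1cc(C)c(O)c(C/C=C(\C)CCC[C@H](C)CBr)c1 | intermediate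
8 | (2R)-2-[(4S)-5-bromo-4-methylpentyl]-6-methoxy-2,8-dimethylchromane | BrC[C@@H](C)CCC[C@]1(C)CCc2cc(OC)cc(C)c2O1 | intermediate
9 | (R)-citronellyl bromide, (6R)-8-bromo-2,6-dimethyloct-2-ene | CC(C)=CCC[C@@H](C)CCBr | starting material
10 | (R)-citronellylmagnesium bromide, [(3R)-3,7-dimethyloct-6-en-1-yl]magnesium bromide | CC(C)=CCC[C@@H](C)CC[Mg]Br | intermediate (not isolated)
11 | (2R)-6-methoxy-2,8-dimethyl-2-[(4R,8S)-4,8,12-trimethyltridec-11-en-1-yl]chromane | CC(C)=CCC[C@@H](C)CCC[C@@H](C)CCC[C@]1(C)CCc2cc(OC)cc(C)c2O1 | intermediate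
12 | (2R)-2,8-dimethyl-2-[(4R,8S)-4,8,12-trimethyltridec-11-en-1-yl]chroman-6-ol | CC(C)=CCC[C@@H](C)CCC[C@@H](C)CCC[C@]1(C)CCc2cc(O)cc(C)c2O1 | target

## Step count and risks

Total step count: 7. Longest linear sequence: 7 (from geranyl acetate 1).

**Most likely to fail, 1 – step 5 (catalytic asymmetric protonative cyclisation; e.e. and turnover are unproven for a phenol adding to a trisubstituted alkene).** The fallback sets out from 6 and comes back at 8, and closes the ring by a chalcogen-initiated instead of a proton-initiated cyclisation. Lewis-base-catalysed enantioselective sulfenoetherification of 6 (N-(phenylsulfanyl)phthalimide, BINAM-derived selenophosphoramide catalyst, MsOH, CH2Cl2, −20 °C) forms a thiiranium ion on one face of the 2'-ene. The phenol opens it at the tertiary carbon (anti, 6-endo) to give (2S)-5-[(2R,3S)-6-methoxy-2,8-dimethyl-3-(phenylsulfanyl)chroman-2-yl]-2-methylpentan-1-ol F1. Raney nickel in ethanol removes the sulfur (no alkene or halide is present at this stage) to give (2S)-5-[(2R)-6-methoxy-2,8-dimethylchroman-2-yl]-2-methylpentan-1-ol F2. Appel bromination (CBr4, PPh3, CH2Cl2) of this alcohol returns the sequence to 8.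

**Most likely to fail, 2 – step 2 (e.e. and facial sense of Ru–BINAP hydrogenation of an α-methyl allylic alcohol are less secure than for geraniol-type substrates; any 7R material ends as an inseparable 4'-epimer).** The fallback sets out from 2 and comes back at 3, and replaces directed hydrogenation by biocatalytic conjugate reduction. MnO2 (CH2Cl2, rt) oxidises 2 to (2E,6E)-3,7-dimethyl-8-oxoocta-2,6-dien-1-yl acetate F3. An Old-Yellow-Enzyme ene-reductase (OYE2, NADP+/glucose/glucose dehydrogenase, pH 7 buffer, 30 °C) reduces only the activated C=C to (2E,7S)-3,7-dimethyl-8-oxooct-2-en-1-yl acetate F4, the (S) sense being the usual one for (E)-α-methyl enals. An alcohol dehydrogenase in the same pot reduces the aldehyde before it can epimerise, giving 3, which is carried into the methanolysis of step 2.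

**Most likely to fail, 3 – step 3 (alumina-mediated allylation with a polar diol: strong adsorption, partial E/Z scrambling or premature racemic ring closure).** The fallback sets out from 5 and comes back at 6, and joins the arene to the C10 unit before that unit is oxidised. The sodium phenoxide of 5 (NaH, toluene, rt) is C-alkylated at its only free ortho position by geranyl bromide F5 to give 2-[(2E)-3,7-dimethylocta-2,6-dien-1-yl]-4-methoxy-6-methylphenol F6. Ac2O/pyridine gives 2-[(2E)-3,7-dimethylocta-2,6-dien-1-yl]-4-methoxy-6-methylphenyl acetate F7, which protects the oxidisable phenol. SeO2/t-BuOOH as in step 1 gives 2-[(2E,6E)-8-hydroxy-3,7-dimethylocta-2,6-dien-1-yl]-4-methoxy-6-methylphenyl acetate F8. Ru(OAc)2[(S)-BINAP]/H2 as in step 2 gives 2-[(2E,7S)-8-hydroxy-3,7-dimethyloct-2-en-1-yl]-4-methoxy-6-methylphenyl acetate F9, and K2CO3/MeOH removes the aryl acetate to give 6.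

## Further compounds

F1 | step 5 | (2S)-5-[(2R,3S)-6-methoxy-2,8-dimethyl-3-(phenylsulfanyl)chroman-2-yl]-2-methylpentan-1-ol | OC[C@@H](C)CCC[C@]1(C)[C@@H](Sc3ccccc3)Cc2cc(OC)cc(C)c2O1
F2 | step 5 | (2S)-5-[(2R)-6-methoxy-2,8-dimethylchroman-2-yl]-2-methylpentan-1-ol | OC[C@@H](C)CCC[C@]1(C)CCc2cc(OC)cc(C)c2O1
F3 | step 2 | (2E,6E)-3,7-dimethyl-8-oxoocta-2,6-dien-1-yl acetate | CC(=O)OC/C=C(\C)CC/C=C(\C)C=O
F4 | step 2 | (2E,7S)-3,7-dimethyl-8-oxooct-2-en-1-yl acetate | CC(=O)OC/C=C(\C)CCC[C@H](C)C=O
F5 | step 3 | geranyl bromide, (2E)-1-bromo-3,7-dimethylocta-2,6-diene | CC(C)=CCC/C(C)=C/CBr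
F6 | step 3 | 2-[(2E)-3,7-dimethylocta-2,6-dien-1-yl]-4-methoxy-6-methylphenol | COc1cc(C)c(O)c(C/C=C(\C)CCC=C(C)C)c1
F7 | step 3 | 2-[(2E)-3,7-dimethylocta-2,6-dien-1-yl]-4-methoxy-6-methylphenyl acetate | COc1cc(C)c(OC(C)=O)c(C/C=C(\C)CCC=C(C)C)c1
F8 | step 3 | 2-[(2E,6E)-8-hydroxy-3,7-dimethylocta-2,6-dien-1-yl]-4-methoxy-6-methylphenyl acetate | COc1cc(C)c(OC(C)=O)c(C/C=C(\C)CC/C=C(\C)CO)c1
F9 | step 3 | 2-[(2E,7S)-8-hydroxy-3,7-dimethyloct-2-en-1-yl]-4-methoxy-6-methylphenyl acetate | COc1cc(C)c(OC(C)=O)c(C/C=C(\C)CCC[C@H](C)CO)c1
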